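Numbering: C9 lactone carbonyl; C8 its α-carbon, bearing C7H2 and ring A; C8' the β-carbon; C9' the ring OCH2; C7' the ketone carbon on ring B.
Cuts: the phenols are masked as benzyl ethers. The C9–OC9' lactone bond is traded for a C9–OC7' lactone (C7' as carbinol, C9' as ester). Then C7'–C8' is cut (aldol), then C8–C8' (enolate alkylation).
Enabling feature: C8' lies between C7', which can be the carbonyl carbon of a ring B aldehyde, and C9', which at the carboxyl level makes C8'–H the one enolizable site of a C9-carboxylate/C9'-ester succinate. The C7' oxygen then sits γ to C9 and can rest there as a five-membered lactone.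
Forward: the ring A propanoate (C7–C8–C9) takes up the C8'–C9' unit, then C7'/ring B with closure of the temporary lactone (C9, C8, C8', C7', O). C9' is reduced, that lactone is opened, C7' is oxidized, and the final lactone (C9, C8, C8', C9', O) closes.
Stereochemistry: C8 (R) comes from an Evans alkylation with (S)-4-benzyloxazolidinone and is never enolized afterwards. C7' is erased by oxidation. C8' (R) is fixed last, by equilibration next to the ketone to the trans lactone.
The C9' ester is allyl so that it can be removed under neutral conditions. The temporary lactone is an electron-rich benzylic ester that strong acid would ionize, with ring A placed to trap the cation.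

Key step: step 5

Remark: from the aldol adduct to the ring-switched keto lactone the material is carried as a mixture of isomers at C7' and/or C8', so the SMILES of those compounds fix C8 only. Isomers of the temporary lactone whose C8 and C8' substituents are trans map onto the cis keto lactone, hence the final equilibration.

Step 1
Reactants: 1 dihydroferulic acid
Product: 2 O-benzyldihydroferulic acid [3-(4-benzyloxy-3-methoxyphenyl)propanoic acid]
Conditions: BnBr (1.2 equiv), NaOH (2.5 equiv), EtOH/H2O, reflux; then aq HCl to pH 2
Reagents that add atoms: benzyl bromide, BrCc1ccccc1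
Why: Williamson ether synthesis on the phenoxide, in which any benzyl ester formed at the carboxylate is saponified again by the excess hydroxide, so that only the aryl benzyl ether remains after acidification.

Step 2
Reactants: 2 O-benzyldihydroferulic acid; 3 (4S)-4-benzyl-1,3-oxazolidin-2-one
Product: 5 (4S)-4-benzyl-3-[3-(4-benzyloxy-3-methoxyphenyl)propanoyl]-1,3-oxazolidin-2-one, via mixed pivalic anhydride 4 (not isolated)
Conditions: tBuCOCl (1.05 equiv), Et3N (2.5 equiv), THF, −20 to 0 °C; then LiCl (1.1 equiv), 3, rt
Reagents that add atoms: pivaloyl chloride, CC(C)(C)C(=O)Cl (its acyl group stands only in 4)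
Why: N-acylation of an oxazolidinone by the mixed-anhydride method, where the tert-butyl group of 4 directs the LiCl-activated oxazolidinone to the unhindered acyl carbon and no stereocentre is touched.

Step 3
Reactants: 5 N-acyl oxazolidinone; 6 allyl bromoacetate
Product: 8 prop-2-enyl (3R)-4-[(4S)-4-benzyl-2-oxo-1,3-oxazolidin-3-yl]-3-[(4-benzyloxy-3-methoxyphenyl)methyl]-4-oxobutanoate, via sodium Z-enolate 7 (not isolated)
Conditions: NaN(SiMe3)2 (1.1 equiv), THF, −78 °C; then 6 (2 equiv), −78 to −40 °C
Reagents that add atoms: sodium bis(trimethylsilyl)amide, C[Si](C)(C)[N-][Si](C)(C)C.[Na+] (its sodium stands only in 7)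
Why: Evans asymmetric alkylation, in which the chelated Z-enolate 7 is shielded on one face by the C4 benzyl group of the (S)-auxiliary, so the bromoacetate forms the C8–C8' bond from the opposite face and sets C8 as (R).

Step 4
Reactants: 8 alkylated imide
Product: 10 (2R)-2-[(4-benzyloxy-3-methoxyphenyl)methyl]-4-oxo-4-(prop-2-enyloxy)butanoic acid, via lithium peroxycarboxylate 9 (not isolated)
Conditions: LiOH (1.6 equiv), 30% aq H2O2 (4 equiv), THF/H2O, 0 °C; then aq Na2SO3; then aq HCl to pH 2
Reagents that add atoms: hydrogen peroxide, OO; lithium hydroxide, [Li+].[OH-] (its lithium stands only in 9)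
Why: Lithium hydroperoxide cleavage of an N-acyloxazolidinone, in which the small and highly nucleophilic hydroperoxide attacks the exocyclic imide carbonyl far faster than the allyl ester and without enolization at C8, and sulfite then reduces the peroxy acid salt 9.

Step 5
Reactants: 10 (R)-succinic half-ester; 11 O-benzylvanillin
Product: 14 prop-2-enyl (4R)-2-(4-benzyloxy-3-methoxyphenyl)-4-[(4-benzyloxy-3-methoxyphenyl)methyl]-5-oxooxolane-3-carboxylate (isomer mixture at C7' and C8'), via dilithio dianion 12 (not isolated), via aldol hydroxy acid 13 (not isolated)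
Conditions: LiN(iPr)2 (2.2 equiv), THF, −78 °C; 11 (1.1 equiv), −78 °C; AcOH, −78 °C, pH 3 work-up; then PPTS (10 mol %), CH2Cl2, rt
Reagents that add atoms: lithium diisopropylamide, CC(C)[N-]C(C)C.[Li+] (its lithium stands only in 12)
Why: The first equivalent of LiN(iPr)2 forms the C9 carboxylate and the second removes a C8'–H to give the allyl ester enolate 12, which adds to the aldehyde carbon of 11 through a closed, lithium-chelated Zimmerman–Traxler type transition state and so forms C7'–C8'. The closest known reaction type is the aldol–lactonization of succinic half-ester dianions with aldehydes that leads to γ-substituted paraconic esters, and the site of enolization is the one used in the alkylation of 2-alkylsuccinic 4-ester dianions. After a cold AcOH quench, which stops retro-aldol cleavage, the C7' hydroxyl of 13 attacks the C9 carboxyl carbon under PPTS catalysis in a 5-exo-trig closure that gives the temporary lactone (ring atoms C9, C8, C8', C7', O). C8' is set under the influence of the C8 benzyl arm in the chelated dianion and C7' by the aldol transition state, but neither outcome matters, because C7' is later oxidized flat and C8' is later equilibrated. The only selectivity needed is enolization at C8' and not at C8, and the negative charge of the adjacent carboxylate secures it and thereby keeps C8 (R). The acid is kept weak because the electron-rich benzylic C7'–O bond would ionize in strong acid and ring A would then capture the cation.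

Step 6
Reactants: 14 temporary lactone allyl ester
Product: 15 (4R)-2-(4-benzyloxy-3-methoxyphenyl)-4-[(4-benzyloxy-3-methoxyphenyl)methyl]-5-oxooxolane-3-carboxylic acid (isomer mixture)
Conditions: Pd(PPh3)4 (5 mol %), PhNHMe (3 equiv), THF, rt
Reagents that add atoms: none
Why: Tsuji–Trost type allyl transfer, in which zerovalent palladium ionizes only the allyl ester and N-methylaniline takes up the allyl group, a neutral unmasking chosen because strong acid would ionize the electron-rich benzylic C7'–O bond of the lactone and let ring A close an aryltetralin.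

Step 7
Reactants: 15 paraconic-type acid
Product: 16 (3R)-5-(4-benzyloxy-3-methoxyphenyl)-3-[(4-benzyloxy-3-methoxyphenyl)methyl]-4-(hydroxymethyl)oxolan-2-one (isomer mixture)
Conditions: BH3·SMe2 (2 equiv), THF, 0 °C to rt; then MeOH
Reagents that add atoms: none
Why: Chemoselective borane reduction of a carboxylic acid through its acyloxyborane, well known for paraconic acids, which brings C9' to CH2OH while the much less reactive lactone carbonyl C9 and the benzyl ethers stay untouched.

Step 8
Reactants: 16 hydroxymethyl lactone
Product: 17 (2R)-4-(4-benzyloxy-3-methoxyphenyl)-2-[(4-benzyloxy-3-methoxyphenyl)methyl]-4-hydroxy-3-(hydroxymethyl)-N-methoxy-N-methylbutanamide (isomer mixture)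
Conditions: MeNH(OMe)·HCl (4 equiv), AlMe3 (4 equiv), CH2Cl2, 0 °C to rt; aq potassium sodium tartrate work-up; used without delay
Reagents that add atoms: N,O-dimethylhydroxylamine hydrochloride, CNOC.Cl
Why: Weinreb aminolysis of a lactone with the aluminium amide made from AlMe3 and the amine salt, which breaks the C9–OC7' bond under non-epimerizing conditions and frees the benzylic alcohol while C9 is held as an amide.

Step 9
Reactants: 17 dihydroxy Weinreb amide
Product: 18 (2R)-4-(4-benzyloxy-3-methoxyphenyl)-2-[(4-benzyloxy-3-methoxyphenyl)methyl]-3-(hydroxymethyl)-N-methoxy-N-methyl-4-oxobutanamide (C8' epimers)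
Conditions: activated MnO2 (20 equiv), CH2Cl2, rt
Reagents that add atoms: none
Why: MnO2 oxidation, selective for benzylic over saturated primary alcohols, turns C7' into the aryl ketone, removes that stereocentre and leaves the C9' hydroxyl as the only partner for C9.

Step 10
Reactants: 18 keto hydroxy amide
Product: 19 (3R)-4-(4-benzyloxy-3-methoxybenzoyl)-3-[(4-benzyloxy-3-methoxyphenyl)methyl]oxolan-2-one (C8' epimers)
Conditions: p-TsOH·H2O (1.2 equiv), CH2Cl2, rt
Reagents that add atoms: none
Why: Acid-promoted lactonization of a γ-hydroxy Weinreb amide (5-exo-trig acyl substitution with loss of the protonated amine) closes the final ring between the C9' oxygen and C9, and no benzylic cation can arise now that C7' is a carbonyl carbon.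

Step 11
Reactants: 19 keto lactone epimers
Product: 20 (3R,4R)-4-(4-benzyloxy-3-methoxybenzoyl)-3-[(4-benzyloxy-3-methoxyphenyl)methyl]oxolan-2-one (trans)
Conditions: DBU (0.3 equiv), toluene, rt to 40 °C
Reagents that add atoms: none
Why: Base-catalysed thermodynamic epimerization through the aryl ketone enolate, as used to turn cis into trans β-acyl and β-alkoxycarbonyl butyrolactones, inverts only C8' (the lactone α-proton at C8 is far less acidic toward an amidine) until benzyl and aroyl groups are trans and C8' is (R), while loss of the ring carboxylate is held back because the C9'–O bond lies near the nodal plane of the exocyclic enolate (the reverse of a 5-endo-trig closure).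

Step 12
Reactants: 20 trans keto lactone dibenzyl ether
Product: 21 (3R,4R)-4-(4-hydroxy-3-methoxybenzoyl)-3-[(4-hydroxy-3-methoxyphenyl)methyl]oxolan-2-one (target)
Conditions: BCl3 (5 equiv), C6HMe5 (6 equiv), CH2Cl2, −78 °C; then MeOH
Reagents that add atoms: none
Why: BCl3-mediated cleavage of aryl benzyl ethers with pentamethylbenzene as a non-basic benzyl cation trap, which at −78 °C spares the aryl methyl ethers, the lactone and the aryl ketone that hydrogenolysis could over-reduce, and leaves both stereocentres alone.

Compound list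
1 | dihydroferulic acid, 3-(4-hydroxy-3-methoxyphenyl)propanoic acid | COc1cc(CCC(=O)O)ccc1O | starting material
2 | 3-(4-benzyloxy-3-methoxyphenyl)propanoic acid | COc1cc(CCC(=O)O)ccc1OCc1ccccc1 | intermediate
3 | (4S)-4-benzyl-1,3-oxazolidin-2-one | O=C1N[C@@H](Cc2ccccc2)CO1 | starting material
4 | 3-(4-benzyloxy-3-methoxyphenyl)propanoic pivalic anhydride | COc1cc(CCC(=O)OC(=O)C(C)(C)C)ccc1OCc1ccccc1 | intermediate
5 | (4S)-4-benzyl-3-[3-(4-benzyloxy-3-methoxyphenyl)propanoyl]-1,3-oxazolidin-2-one | COc1cc(CCC(=O)N2C(=O)OC[C@@H]2Cc2ccccc2)ccc1OCc1ccccc1 | intermediate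
6 | allyl bromoacetate | C=CCOC(=O)CBr | starting material
7 | sodium Z-enolate of 5 | [Na+].[O-]/C(=C\Cc1ccc(OCc2ccccc2)c(OC)c1)N1C(=O)OC[C@@H]1Cc1ccccc1 | intermediate
8 | prop-2-enyl (3R)-4-[(4S)-4-benzyl-2-oxo-1,3-oxazolidin-3-yl]-3-[(4-benzyloxy-3-methoxyphenyl)methyl]-4-oxobutanoate | O=C(N1C(=O)OC[C@@H]1Cc1ccccc1)[C@H](Cc1ccc(OCc2ccccc2)c(OC)c1)CC(=O)OCC=C | intermediate
9 | lithium (2R)-2-[(4-benzyloxy-3-methoxyphenyl)methyl]-4-oxo-4-(prop-2-enyloxy)butaneperoxoate | [Li+].[O-]OC(=O)[C@H](Cc1ccc(OCc2ccccc2)c(OC)c1)CC(=O)OCC=C | intermediate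
10 | (2R)-2-[(4-benzyloxy-3-methoxyphenyl)methyl]-4-oxo-4-(prop-2-enyloxy)butanoic acid | OC(=O)[C@H](Cc1ccc(OCc2ccccc2)c(OC)c1)CC(=O)OCC=C | intermediate
11 | O-benzylvanillin, 4-benzyloxy-3-methoxybenzaldehyde | COc1cc(C=O)ccc1OCc1ccccc1 | starting material
12 | dilithium C9 carboxylate / C8' allyl ester enolate of 10 | [Li+].[Li+].[O-]C(=O)[C@H](Cc1ccc(OCc2ccccc2)c(OC)c1)C=C([O-])OCC=C | intermediate
13 | (2R)-2-[(4-benzyloxy-3-methoxyphenyl)methyl]-3-[(4-benzyloxy-3-methoxyphenyl)(hydroxy)methyl]-4-oxo-4-(prop-2-enyloxy)butanoic acid, isomers at C7' and C8' | OC(=O)[C@H](Cc1ccc(OCc2ccccc2)c(OC)c1)C(C(=O)OCC=C)C(O)c1ccc(OCc2ccccc2)c(OC)c1 | intermediate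
14 | prop-2-enyl (4R)-2-(4-benzyloxy-3-methoxyphenyl)-4-[(4-benzyloxy-3-methoxyphenyl)methyl]-5-oxooxolane-3-carboxylate, isomers at C7' and C8' | COc1cc(C[C@H]2C(=O)OC(c3ccc(OCc4ccccc4)c(OC)c3)C2C(=O)OCC=C)ccc1OCc1ccccc1 | intermediate
15 | (4R)-2-(4-benzyloxy-3-methoxyphenyl)-4-[(4-benzyloxy-3-methoxyphenyl)methyl]-5-oxooxolane-3-carboxylic acid, isomers at C7' and C8' | COc1cc(C[C@H]2C(=O)OC(c3ccc(OCc4ccccc4)c(OC)c3)C2C(=O)O)ccc1OCc1ccccc1 | intermediate
16 | (3R)-5-(4-benzyloxy-3-methoxyphenyl)-3-[(4-benzyloxy-3-methoxyphenyl)methyl]-4-(hydroxymethyl)oxolan-2-one, isomers at C7' and C8' | COc1cc(C[C@H]2C(=O)OC(c3ccc(OCc4ccccc4)c(OC)c3)C2CO)ccc1OCc1ccccc1 | intermediate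
17 | (2R)-4-(4-benzyloxy-3-methoxyphenyl)-2-[(4-benzyloxy-3-methoxyphenyl)methyl]-4-hydroxy-3-(hydroxymethyl)-N-methoxy-N-methylbutanamide, isomers at C7' and C8' | CON(C)C(=O)[C@H](Cc1ccc(OCc2ccccc2)c(OC)c1)C(CO)C(O)c1ccc(OCc2ccccc2)c(OC)c1 | intermediate
18 | (2R)-4-(4-benzyloxy-3-methoxyphenyl)-2-[(4-benzyloxy-3-methoxyphenyl)methyl]-3-(hydroxymethyl)-N-methoxy-N-methyl-4-oxobutanamide, C8' epimers | CON(C)C(=O)[C@H](Cc1ccc(OCc2ccccc2)c(OC)c1)C(CO)C(=O)c1ccc(OCc2ccccc2)c(OC)c1 | intermediate
19 | (3R)-4-(4-benzyloxy-3-methoxybenzoyl)-3-[(4-benzyloxy-3-methoxyphenyl)methyl]oxolan-2-one, C8' epimers | COc1cc(C[C@H]2C(=O)OCC2C(=O)c2ccc(OCc3ccccc3)c(OC)c2)ccc1OCc1ccccc1 | intermediate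
20 | (3R,4R)-4-(4-benzyloxy-3-methoxybenzoyl)-3-[(4-benzyloxy-3-methoxyphenyl)methyl]oxolan-2-one | COc1cc(C[C@H]2C(=O)OC[C@@H]2C(=O)c2ccc(OCc3ccccc3)c(OC)c2)ccc1OCc1ccccc1 | intermediate
21 | (3R,4R)-4-(4-hydroxy-3-methoxybenzoyl)-3-[(4-hydroxy-3-methoxyphenyl)methyl]oxolan-2-one | COc1cc(C[C@H]2C(=O)OC[C@@H]2C(=O)c2ccc(O)c(OC)c2)ccc1O | target

Total step count: 12. Longest linear sequence: 12 steps (1 to 21); 3, 6 and 11 are bought.

Steps most likely to fail

Step 5. The aldol addition to the electron-rich aldehyde may reverse before the quench. The allyl ester enolate may decay by sigmatropic or ketene-type pathways if the temperature drifts. C7' may ionize during the acid-assisted ring closure. The fallback sets out from imide 8 instead of acid 10, so step 4 is skipped. One equivalent of LiN(iPr)2 in THF at −78 °C should remove only a C8'–H, because allylic 1,3-strain holds the C8–H bond of the α-branched imide in the carbonyl plane. This gives the C8' lithium ester enolate F1. After addition of 11 and warming to 0 °C, the C7' alkoxide attacks the activated imide carbonyl C9 and expels the oxazolidinone. The same C7'–C8' bond and the same lactone thus form without any acid, and the irreversible acyl transfer drains the aldol equilibrium. The route is rejoined at 14.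

Step 8. The aluminium amide may attack the hindered carbonyl slowly, and the diol amide may close back through the C7' hydroxyl during work-up. The fallback sets out from 16 and uses a carboxylate instead of an amide as the open form. LiOH in THF/H2O gives the lithium dihydroxy carboxylate F2. After removal of the solvents, this salt is oxidized with MnO2 in acetone to the lithium keto hydroxy carboxylate F3. Cold dilute HCl then frees an acid whose only remaining hydroxyl is the one on C9', so it closes by itself. The route is rejoined at 19.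

Step 11. The enolate may lose the ring carboxylate by β-elimination. The equilibration may stay incomplete. Long exposure to base may erode C8. The fallback leaves the enolate manifold and reverses the order of the last two operations. It sets out from 19, which is debenzylated first with BCl3 and C6HMe5 at −78 °C to the bisphenol C8' epimer mixture F4. With no benzyl ethers left to lose, F4 can be warmed with p-TsOH in dioxane. C8' then inverts through the neutral enol, and C8 is safe because a ketone enolizes in acid much faster than a lactone. The route is rejoined at 21.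

Further compounds
F1 | step 5 | C8' lithium ester enolate of imide 8 | O=C(N1C(=O)OC[C@@H]1Cc1ccccc1)[C@H](Cc1ccc(OCc2ccccc2)c(OC)c1)C=C([O-])OCC=C.[Li+]
F2 | step 8 | lithium dihydroxy carboxylate, lithium (2R)-4-(4-benzyloxy-3-methoxyphenyl)-2-[(4-benzyloxy-3-methoxyphenyl)methyl]-4-hydroxy-3-(hydroxymethyl)butanoate | [Li+].[O-]C(=O)[C@H](Cc1ccc(OCc2ccccc2)c(OC)c1)C(CO)C(O)c1ccc(OCc2ccccc2)c(OC)c1
F3 | step 8 | lithium keto hydroxy carboxylate, lithium (2R)-4-(4-benzyloxy-3-methoxyphenyl)-2-[(4-benzyloxy-3-methoxyphenyl)methyl]-3-(hydroxymethyl)-4-oxobutanoate | [Li+].[O-]C(=O)[C@H](Cc1ccc(OCc2ccccc2)c(OC)c1)C(CO)C(=O)c1ccc(OCc2ccccc2)c(OC)c1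
F4 | step 11 | bisphenol C8' epimer mixture, (3R)-4-(4-hydroxy-3-methoxybenzoyl)-3-[(4-hydroxy-3-methoxyphenyl)methyl]oxolan-2-one | COc1cc(C[C@H]2C(=O)OCC2C(=O)c2ccc(O)c(OC)c2)ccc1O
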